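**Retrosynthetic overview**
- The strategy rests on the two disubstituted alkenes of the target: C3=C4 of the 2H-pyran ring (ring B, fused to benzene ring A) and the Cα=Cβ bond of the feruloyl ester on ring C. Each can be cut back to two terminal alkenes, and the only stereocentre, quaternary C2, lies outside both.
- Key disconnection: both alkenes are made in one flask by olefin metathesis of a triene (aryl vinyl, tertiary vinyl, acrylate) with 2-methoxy-4-vinylphenol. Ring-closing metathesis builds ring B first, then cross metathesis builds the E-cinnamate.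
- The triene comes from acryloylation of a primary alcohol. That alcohol is unmasked after Wittig methylenation of an aryl aldehyde, whose aryl tertiary-alkyl ether bond is made by SNAr of a tertiary alkoxide on an ortho-formyl aryl fluoride.
- The tertiary alcohol comes from (S)-2-methylglycidol (trityl ether, then sulfonium-ylide opening to the vinyl carbinol), so C2 is taken from the chiral pool and its C–O bond is never broken. The aryl fluoride comes from 4'-fluoro-3'-methoxyacetophenone (ketal, then formylation next to fluorine).
- Ring order: rings A and C are bought; ring B is the only ring formed, in the last step.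

Key step: step 9

Remark: 2H-chromene numbering is used (O1, C2, C3=C4). C2 of the target is R. The same spatial arrangement is labelled S in the glycidol and R in every later compound only because the CIP ranking of the CH2O arm changes. A trityl ether is chosen for the primary oxygen because a silyl ether could migrate onto the neighbouring tertiary alkoxide during the SNAr step.

**Route**

Step 1
Reactants: 1 (S)-2-methylglycidol
Product: 2 (R)-2-methyl-2-[(trityloxy)methyl]oxirane
Conditions: TrCl, Et3N, DMAP (cat.), CH2Cl2, 0 °C → rt
Reagents that add atoms: trityl chloride, ClC(c1ccccc1)(c1ccccc1)c1ccccc1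
Why: O-tritylation of the primary alcohol under amine base leaves the acid-sensitive 2,2-disubstituted epoxide and its stereocentre untouched and installs a base-stable, non-migrating, acid-labile ether.

Step 2
Reactants: 2 (R)-2-methyl-2-[(trityloxy)methyl]oxirane
Product: 3 (R)-2-methyl-1-(trityloxy)but-3-en-2-ol
Conditions: Me3S+ I− (4 equiv), n-BuLi (3.9 equiv), THF, −10 °C; then 2, −10 °C → rt
Reagents that add atoms: trimethylsulfonium iodide, C[S+](C)C.[I-]
Why: One-carbon epoxide-to-allylic-alcohol homologation with dimethylsulfonium methylide, in which the ylide opens the epoxide at its unsubstituted CH2 terminus and the β-alkoxy sulfonium salt then eliminates Me2S through its own ylide, so the C–O bond at the quaternary stereocentre is never broken and its configuration is retained.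

Step 3
Reactants: 4 4'-fluoro-3'-methoxyacetophenone
Product: 5 2-(4-fluoro-3-methoxyphenyl)-2-methyl-1,3-dioxolane
Conditions: HOCH2CH2OH, p-TsOH·H2O (cat.), toluene, reflux, azeotropic removal of water
Reagents that add atoms: ethylene glycol, OCCO
Why: Acid-catalysed ketalisation masks the enolisable, electrophilic acetyl group for the organolithium, alkoxide and ylide steps that follow.

Step 4
Reactants: 5 2-(4-fluoro-3-methoxyphenyl)-2-methyl-1,3-dioxolane
Product: 6 2-fluoro-3-methoxy-5-(2-methyl-1,3-dioxolan-2-yl)benzaldehyde
Conditions: n-BuLi, PMDTA, THF, −78 °C; DMF, −78 → −40 °C; aq. NH4Cl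
Reagents that add atoms: N,N-dimethylformamide, CN(C)C=O
Why: Directed ortho-metalation in which, with lithium saturated by the triamine, deprotonation follows C–H acidity and should occur next to fluorine instead of between the methoxy and ketal groups, and the aryllithium, kept cold to prevent loss of LiF to an aryne, is formylated by DMF.

Step 5
Reactants: 3 (R)-2-methyl-1-(trityloxy)but-3-en-2-ol; 6 2-fluoro-3-methoxy-5-(2-methyl-1,3-dioxolan-2-yl)benzaldehyde
Product: 7 (R)-3-methoxy-5-(2-methyl-1,3-dioxolan-2-yl)-2-{[2-methyl-1-(trityloxy)but-3-en-2-yl]oxy}benzaldehyde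
Conditions: 3, KH (1.0 equiv), THF, 0 °C; then 6, DMF, 0 °C → rt
Reagents that add atoms: none
Why: Nucleophilic aromatic substitution by addition–elimination through a Meisenheimer adduct, in which the potassium tertiary alkoxide displaces the fluoride activated by the ortho-formyl group, the ketal rules out enolate chemistry, and the carbinol C–O bond is not broken so the R configuration is kept.

Step 6
Reactants: 7 (R)-3-methoxy-5-(2-methyl-1,3-dioxolan-2-yl)-2-{[2-methyl-1-(trityloxy)but-3-en-2-yl]oxy}benzaldehyde
Product: 8 (R)-2-[3-methoxy-4-{[2-methyl-1-(trityloxy)but-3-en-2-yl]oxy}-5-vinylphenyl]-2-methyl-1,3-dioxolane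
Conditions: Ph3PCH3Br, KOtBu, THF, 0 °C → rt
Reagents that add atoms: methyltriphenylphosphonium bromide, C[P+](c1ccccc1)(c1ccccc1)c1ccccc1.[Br-]
Why: Wittig methylenation of the non-enolisable aryl aldehyde gives the styrene while the ketal, the trityl ether and the base-stable quaternary stereocentre are unaffected.

Step 7
Reactants: 8 (R)-2-[3-methoxy-4-{[2-methyl-1-(trityloxy)but-3-en-2-yl]oxy}-5-vinylphenyl]-2-methyl-1,3-dioxolane
Product: 9 (R)-1-{4-[(1-hydroxy-2-methylbut-3-en-2-yl)oxy]-3-methoxy-5-vinylphenyl}ethan-1-one
Conditions: 1 M HCl (aq), THF, rt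
Reagents that add atoms: water, O
Why: Mild aqueous acid hydrolyses the electron-rich aryl methyl ketal and cleaves the trityl ether in one operation, while the aryl tertiary-alkyl ether should persist because its ionisation is disfavoured by the β-oxygen and by the weakly basic aryl ether oxygen, and no alkoxide is generated that could start a Smiles-type aryl migration.

Step 8
Reactants: 9 (R)-1-{4-[(1-hydroxy-2-methylbut-3-en-2-yl)oxy]-3-methoxy-5-vinylphenyl}ethan-1-one; 10 acryloyl chloride
Product: 11 (R)-2-(4-acetyl-2-methoxy-6-vinylphenoxy)-2-methylbut-3-en-1-yl acrylate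
Conditions: Et3N, CH2Cl2, −10 → 0 °C
Reagents that add atoms: none
Why: Acylation of the primary alcohol by the acid chloride under amine base is fast at low temperature and leaves the ketone, both vinyl groups and the stereocentre unchanged.

Step 9
Reactants: 11 (R)-2-(4-acetyl-2-methoxy-6-vinylphenoxy)-2-methylbut-3-en-1-yl acrylate; 12 2-methoxy-4-vinylphenol
Product: 14 (R)-(6-acetyl-8-methoxy-2-methyl-2H-chromen-2-yl)methyl (E)-3-(4-hydroxy-3-methoxyphenyl)acrylate, via chromene acrylate 13 (not isolated)
Conditions: RuCl2(H2IMes)(=CH-C6H4-2-OiPr) [second-generation Hoveyda–Grubbs catalyst, H2IMes = 1,3-dimesitylimidazolidin-2-ylidene] (5 mol%), CH2Cl2 (0.02 M), 40 °C, Ar sparge; then 12 (4 equiv, two portions) and more catalyst (5 mol%), 40 °C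
Reagents that add atoms: none
Why: The ruthenium alkylidene exchanges onto the aryl vinyl group of 11, and the resulting benzylidene adds to the hindered tertiary vinyl group through a metallacyclobutane ([2+2] cycloaddition and cycloreversion), releasing ethylene and closing ring B by a six-membered ring-closing metathesis that forms the C3=C4 bond and gives 13. The closest known reactions are the ring-closing metathesis of 2-(allyloxy)styrenes to 2H-chromenes, including 2,2-disubstituted ones, and the cross metathesis of acrylates with styrenes to E-cinnamates, here run one after the other in the same flask. No stereocentre is formed, and quaternary C2, which bears no hydrogen and takes no part in the metallacycles, is carried through unchanged. The step needs chemoselective pairing of four alkenes: the styrene of 11 loads fastest and can only close on the tertiary vinyl group, because closure on the acrylate would need a nine-membered ring, while the competing six-membered lactone closure between acrylate and tertiary vinyl group would have to start from one of the two alkenes that initiate slowly. Adding 12 only after ring closure keeps it from coupling with the aryl vinyl group; the acrylate of 13, which does not homodimerise, then couples with the electron-rich styrene 12, whose free phenol the catalyst tolerates, and surplus 12 ends as its stilbene dimer, to be removed by chromatography. The E geometry should follow from thermodynamic control in the reversible metathesis, the conjugated trans-cinnamate being strongly favoured.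

**Compound list**
1 | (S)-2-methylglycidol | OC[C@@]1(C)CO1 | starting material
2 | (R)-2-methyl-2-[(trityloxy)methyl]oxirane | C(c1ccccc1)(c1ccccc1)(c1ccccc1)OC[C@@]1(C)CO1 | intermediate
3 | (R)-2-methyl-1-(trityloxy)but-3-en-2-ol | C(c1ccccc1)(c1ccccc1)(c1ccccc1)OC[C@@](O)(C)C=C | intermediate
4 | 4'-fluoro-3'-methoxyacetophenone | CC(=O)c1ccc(F)c(OC)c1 | starting material
5 | 2-(4-fluoro-3-methoxyphenyl)-2-methyl-1,3-dioxolane | CC1(OCCO1)c1ccc(F)c(OC)c1 | intermediate
6 | 2-fluoro-3-methoxy-5-(2-methyl-1,3-dioxolan-2-yl)benzaldehyde | O=Cc1cc(C2(C)OCCO2)cc(OC)c1F | intermediate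
7 | (R)-3-methoxy-5-(2-methyl-1,3-dioxolan-2-yl)-2-{[2-methyl-1-(trityloxy)but-3-en-2-yl]oxy}benzaldehyde | C(c1ccccc1)(c1ccccc1)(c1ccccc1)OC[C@@](Oc1c(C=O)cc(C2(C)OCCO2)cc1OC)(C)C=C | intermediate
8 | (R)-2-[3-methoxy-4-{[2-methyl-1-(trityloxy)but-3-en-2-yl]oxy}-5-vinylphenyl]-2-methyl-1,3-dioxolane | C(c1ccccc1)(c1ccccc1)(c1ccccc1)OC[C@@](Oc1c(C=C)cc(C2(C)OCCO2)cc1OC)(C)C=C | intermediate
9 | (R)-1-{4-[(1-hydroxy-2-methylbut-3-en-2-yl)oxy]-3-methoxy-5-vinylphenyl}ethan-1-one | OC[C@@](Oc1c(C=C)cc(C(C)=O)cc1OC)(C)C=C | intermediate
10 | acryloyl chloride | C=CC(=O)Cl | starting material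
11 | (R)-2-(4-acetyl-2-methoxy-6-vinylphenoxy)-2-methylbut-3-en-1-yl acrylate | C=CC(=O)OC[C@@](Oc1c(C=C)cc(C(C)=O)cc1OC)(C)C=C | intermediate
12 | 2-methoxy-4-vinylphenol | C=Cc1ccc(O)c(OC)c1 | starting material
13 | (R)-(6-acetyl-8-methoxy-2-methyl-2H-chromen-2-yl)methyl acrylate (chromene acrylate, not isolated) | C=CC(=O)OC[C@@]1(C)C=Cc2cc(C(C)=O)cc(OC)c2O1 | intermediate
14 | (R)-(6-acetyl-8-methoxy-2-methyl-2H-chromen-2-yl)methyl (E)-3-(4-hydroxy-3-methoxyphenyl)acrylate (CNP0168033.1) | COc1cc(/C=C/C(=O)OC[C@@]2(C)C=Cc3cc(C(C)=O)cc(OC)c3O2)ccc1O | target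

**Totals**
Total step count: 9.
Longest linear sequence: 7 steps (steps 1, 2, 5, 6, 7, 8, 9 from (S)-2-methylglycidol; the arene branch, steps 3, 4, 5, 6, 7, 8, 9, is equally long).

**Steps most likely to fail**

1. Step 9 (one-pot ring-closing and cross metathesis). The catalyst may initiate at the acrylate or the tertiary vinyl group and close the six-membered lactone, which consumes the vinyl group needed for ring B. The cross metathesis may also stall because the vinylphenol is diverted into homodimerisation or oligomerisation. The fallback sets out from alcohol 9, before the acrylate is installed, and separates the two events. Ring-closing metathesis of 9 alone with RuCl2(H2IMes)(=CH-C6H4-2-OiPr) in CH2Cl2 at 40 °C, where no lactone closure is possible, should give the chromene alcohol (R)-1-[2-(hydroxymethyl)-8-methoxy-2-methyl-2H-chromen-6-yl]ethan-1-one F1. Steglich esterification of F1 with commercial (E)-4-acetoxy-3-methoxycinnamic acid (CC(=O)Oc1ccc(/C=C/C(O)=O)cc1OC; EDC·HCl, DMAP, CH2Cl2, rt) should give the aryl acetate (R)-(6-acetyl-8-methoxy-2-methyl-2H-chromen-2-yl)methyl (E)-3-(4-acetoxy-3-methoxyphenyl)acrylate F2. Selective aminolysis of the phenolic acetate (pyrrolidine, CH2Cl2, 0 °C) comes back to the route at target 14.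

2. Step 5 (SNAr of the tertiary alkoxide). Reversible addition of the hindered alkoxide to the formyl group and base-induced hydride-transfer disproportionation of the aldehyde may outrun the slow attack at the C–F carbon, which is flanked on both sides. The fallback sets out from aldehyde 6 and replaces the formyl activator by a nitrile, which is more strongly activating and tolerates alkoxide and heat. Oxidative amination of 6 (I2, aq. NH3, THF, rt) should give 2-fluoro-3-methoxy-5-(2-methyl-1,3-dioxolan-2-yl)benzonitrile F3. SNAr with the potassium alkoxide of 3 (KH, THF, 0 °C; then F3, DMF, rt → 60 °C) should give (R)-3-methoxy-5-(2-methyl-1,3-dioxolan-2-yl)-2-{[2-methyl-1-(trityloxy)but-3-en-2-yl]oxy}benzonitrile F4. Partial reduction (i-Bu2AlH, toluene, −78 °C; aq. potassium sodium tartrate, then brief cold aq. citric acid to hydrolyse the imine) comes back to the route at aldehyde 7.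

3. Step 4 (formylation next to fluorine). Metalation may occur between the methoxy and ketal groups, where lithium can be chelated, instead of next to fluorine, and the ortho-fluoro aryllithium may lose LiF to an aryne. The fallback sets out from ketal 5 and fixes the position by steric control instead of acidity. Iridium-catalysed C–H borylation ([Ir(OMe)(cod)]2, 4,4'-di-tert-butyl-2,2'-bipyridine, B2pin2, THF, 80 °C) can only reach the C–H flanked by fluorine and hydrogen, since the other two are blocked by the ketal-bearing carbon. It should give 2-[4-fluoro-3-methoxy-5-(4,4,5,5-tetramethyl-1,3,2-dioxaborolan-2-yl)phenyl]-2-methyl-1,3-dioxolane F5. Ipso-iodination (NaI, TsN(Cl)Na, THF/H2O, rt) should give 2-(4-fluoro-3-iodo-5-methoxyphenyl)-2-methyl-1,3-dioxolane F6. Iodine–magnesium exchange (i-PrMgCl·LiCl, THF, −40 °C) followed by DMF comes back to the route at aldehyde 6.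

Further compounds
F1 | step 9 | (R)-1-[2-(hydroxymethyl)-8-methoxy-2-methyl-2H-chromen-6-yl]ethan-1-one | OC[C@@]1(C)C=Cc2cc(C(C)=O)cc(OC)c2O1
F2 | step 9 | (R)-(6-acetyl-8-methoxy-2-methyl-2H-chromen-2-yl)methyl (E)-3-(4-acetoxy-3-methoxyphenyl)acrylate | COc1cc(/C=C/C(=O)OC[C@@]2(C)C=Cc3cc(C(C)=O)cc(OC)c3O2)ccc1OC(C)=O
F3 | step 5 | 2-fluoro-3-methoxy-5-(2-methyl-1,3-dioxolan-2-yl)benzonitrile | N#Cc1cc(C2(C)OCCO2)cc(OC)c1F
F4 | step 5 | (R)-3-methoxy-5-(2-methyl-1,3-dioxolan-2-yl)-2-{[2-methyl-1-(trityloxy)but-3-en-2-yl]oxy}benzonitrile | C(c1ccccc1)(c1ccccc1)(c1ccccc1)OC[C@@](Oc1c(C#N)cc(C2(C)OCCO2)cc1OC)(C)C=C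
F5 | step 4 | 2-[4-fluoro-3-methoxy-5-(4,4,5,5-tetramethyl-1,3,2-dioxaborolan-2-yl)phenyl]-2-methyl-1,3-dioxolane | CC1(OCCO1)c1cc(OC)c(F)c(B2OC(C)(C)C(C)(C)O2)c1
F6 | step 4 | 2-(4-fluoro-3-iodo-5-methoxyphenyl)-2-methyl-1,3-dioxolane | CC1(OCCO1)c1cc(OC)c(F)c(I)c1
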